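**Plan**
- Retrosynthesis: once the C8–O benzyl and C3–Cl bonds are cleared, ring C is cut at C2–C3 and C3–C4, which removes C3. C3 is the only hydrogen-bearing carbon of the pyranone and lies between C2 (bonded to O1 and ring B) and the C4 carbonyl, so its removal leaves a 2-aryl-3-siloxybenzofuran whose C2=C3 enol ether bond can take that carbon back as a carbene.
- The benzofuran is then cut at the ketone–arene bond C3–C3a (Friedel–Crafts) and at the ether bond O1–C2 (Williamson), giving a ring A phenol and a ring B α-bromo arylacetate.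
- Forward: the ring A phenol (three steps) and the bromo ester (two steps) are joined through oxygen, and the furanone ring closes. O-Silylation aromatises it to the benzofuran, dichlorocarbene enlarges the furan to ring C, and hydrogenolysis removes chlorine and benzyl.
- Stereochemistry: the target is achiral; the stereocentres of intermediates are racemic and vanish on silylation and on ring expansion.

Key step: step 10

Remark: compounds 10, 11, 12, 13, 14 and 17 are racemic (in 17 the ring fusion can only be cis), so their SMILES carry no stereodescriptors. 2,3,4-Trimethoxyphenol is taken as a catalogue compound.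

**Route**

Step 1
Reactants: 1 2,3,4-trimethoxyphenol
Product: 3 2-hydroxy-3,4,5-trimethoxybenzaldehyde, via hydroxymethylphenol 2 (not isolated)
Conditions: (CH2O)n, MgCl2, Et3N, MeCN, reflux; aq HCl
Reagents that add atoms: paraformaldehyde (reacting as formaldehyde), C=O
Why: Casnati–Skattebøl ortho-formylation, in which the magnesium phenoxide delivers formaldehyde to C6, the only free position ortho to the hydroxyl, and a second formaldehyde oxidises the benzylic alkoxide to the aldehyde by hydride transfer.

Step 2
Reactants: 3 2-hydroxy-3,4,5-trimethoxybenzaldehyde; 4 benzyl bromide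
Product: 5 2-benzyloxy-3,4,5-trimethoxybenzaldehyde
Conditions: K2CO3, DMF, 60 °C
Reagents that add atoms: none
Why: Williamson etherification of the phenoxide with a reactive benzylic bromide in a dipolar aprotic solvent should be clean, since no other nucleophilic site is present.

Step 3
Reactants: 5 2-benzyloxy-3,4,5-trimethoxybenzaldehyde
Product: 7 2-benzyloxy-3,4,5-trimethoxyphenol, via aryl formate 6 (not isolated)
Conditions: mCPBA, CH2Cl2, 0 °C to rt; then K2CO3 (cat.), MeOH, rt
Reagents that add atoms: mCPBA, O=C(OO)c1cccc(Cl)c1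
Why: Baeyer–Villiger (Dakin-type) oxidation, in which the aryl group carrying ortho and para alkoxy donors migrates in preference to hydride, followed by mild methanolysis of the formate that leaves the benzyl and methyl ethers untouched.

Step 4
Reactants: 8 3,4,5-trimethoxyphenylacetic acid
Product: 9 methyl 3,4,5-trimethoxyphenylacetate
Conditions: MeOH, H2SO4 (cat.), reflux
Reagents that add atoms: methanol, CO
Why: Fischer esterification driven by methanol as solvent.

Step 5
Reactants: 9 methyl 3,4,5-trimethoxyphenylacetate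
Product: 10 methyl 2-bromo-2-(3,4,5-trimethoxyphenyl)acetate (racemic)
Conditions: NBS, AIBN (cat.), PhCF3, 80 °C
Reagents that add atoms: N-bromosuccinimide, O=C1CCC(=O)N1Br
Why: Wohl–Ziegler bromination, in which the C–H bond that is both benzylic and α to the ester should be abstracted by the radical chain in a non-polar solvent faster than ionic bromination of the trimethoxyarene can occur.

Step 6
Reactants: 7 2-benzyloxy-3,4,5-trimethoxyphenol; 10 methyl 2-bromo-2-(3,4,5-trimethoxyphenyl)acetate
Product: 11 methyl 2-(2-benzyloxy-3,4,5-trimethoxyphenoxy)-2-(3,4,5-trimethoxyphenyl)acetate (racemic)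
Conditions: K2CO3, acetone, reflux
Reagents that add atoms: none
Why: Williamson ether synthesis by SN2 displacement at a secondary α-bromo ester that cannot eliminate, which forms the O1–C2 bond of the later heterocycle.

Step 7
Reactants: 11 methyl 2-(2-benzyloxy-3,4,5-trimethoxyphenoxy)-2-(3,4,5-trimethoxyphenyl)acetate
Product: 12 2-(2-benzyloxy-3,4,5-trimethoxyphenoxy)-2-(3,4,5-trimethoxyphenyl)acetic acid (racemic)
Conditions: LiOH·H2O, THF–MeOH–H2O, rt; then aq HCl
Reagents that add atoms: lithium hydroxide, [Li+].[OH-]
Why: Saponification of a methyl ester at room temperature, to which the aryl ethers are inert and for which the racemic α-centre is of no consequence.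

Step 8
Reactants: 12 2-(2-benzyloxy-3,4,5-trimethoxyphenoxy)-2-(3,4,5-trimethoxyphenyl)acetic acid
Product: 14 7-benzyloxy-4,5,6-trimethoxy-2-(3,4,5-trimethoxyphenyl)benzofuran-3(2H)-one (racemic), via mixed trifluoroacetic anhydride 13 (not isolated)
Conditions: (CF3CO)2O, CH2Cl2, 0 °C to rt, Ar; aq NaHCO3
Reagents that add atoms: none
Why: Intramolecular Friedel–Crafts acylation through the mixed anhydride closes the five-membered ring onto the single free carbon of ring A, which is ortho and para to alkoxy donors, under conditions mild enough to keep the benzyl ether and the methoxyl next to the new ketone.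

Step 9
Reactants: 14 7-benzyloxy-4,5,6-trimethoxy-2-(3,4,5-trimethoxyphenyl)benzofuran-3(2H)-one
Product: 15 7-benzyloxy-3-(tert-butyldimethylsilyloxy)-4,5,6-trimethoxy-2-(3,4,5-trimethoxyphenyl)benzofuran
Conditions: TBSOTf, Et3N, CH2Cl2, 0 °C, Ar
Reagents that add atoms: tert-butyldimethylsilyl trifluoromethanesulfonate, CC(C)(C)[Si](C)(C)OS(=O)(=O)C(F)(F)F
Why: Soft enolisation and O-silylation (silyl enol ether formation) of a ketone whose enol form is an aromatic benzofuran, so that O-silylation should be strongly favoured and the air-sensitive C2–H is removed.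

Step 10
Reactants: 15 7-benzyloxy-3-(tert-butyldimethylsilyloxy)-4,5,6-trimethoxy-2-(3,4,5-trimethoxyphenyl)benzofuran; 16 chloroform
Product: 19 8-benzyloxy-3-chloro-5,6,7,3',4',5'-hexamethoxyflavone, via dichlorocyclopropane adduct 17 (not isolated), via siloxyflavylium chloride 18 (not isolated)
Conditions: KOtBu, THF–hexane, −30 °C to rt; aq NH4Cl
Reagents that add atoms: none
Why: Proposed new method: dichlorocarbene generated from chloroform and KOtBu should add as an electrophile to the C2=C3 bond of 15, the only π bond that is at once an aryl enol ether (through O1) and a silyl enol ether, to give the cis-fused dichlorocyclopropane 17 by [2+1] cycloaddition. Ionisation of the endo C–Cl bond is concerted with disrotatory opening of the cyclopropane bond shared with the furan ring, so ring C arises by one-carbon expansion of the five-membered ring, not by cyclisation, and the aromatic 3-chloro-4-siloxyflavylium ion 18 results. Chloride then removes the silyl group from the C4 oxygen and releases the pyran-4-one 19. The closest known reaction types are the dihalocarbene ring expansion of cyclic silyl enol ethers to 2-halo-2-enones and the Ciamician–Dennstedt-type expansion of benzofurans and indoles to chromenes and quinolines, neither of which has been shown on a 3-siloxybenzofuran. No stereocentre is present in 19, and the two stereocentres of 17 are erased on opening. The step needs chemoselectivity for the furan C2=C3 bond over the two trimethoxyarenes and fidelity in where the carbon is inserted; the combined donation of O1 and the siloxy oxygen into that one bond secures the first, and the fact that only cleavage of the shared bond leads to an aromatic cation secures the second.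

Step 11
Reactants: 19 8-benzyloxy-3-chloro-5,6,7,3',4',5'-hexamethoxyflavone
Product: 20 8-hydroxy-5,6,7,3',4',5'-hexamethoxyflavone
Conditions: H2 (1 atm), 10% Pd/C, NaOAc, EtOAc–MeOH, rt
Reagents that add atoms: none
Why: Catalytic hydrogenolysis over palladium on carbon should cleave the benzylic C–O bond and the activated vinylic C–Cl bond while acetate buffers the HCl formed, and stopping after two equivalents of hydrogen should spare the C2=C3 bond.

**Compound list**

1 | 2,3,4-trimethoxyphenol | COc1ccc(O)c(OC)c1OC | starting material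
2 | 6-(hydroxymethyl)-2,3,4-trimethoxyphenol (not isolated) | COc1cc(CO)c(O)c(OC)c1OC | intermediate
3 | 2-hydroxy-3,4,5-trimethoxybenzaldehyde | COc1cc(C=O)c(O)c(OC)c1OC | intermediate
4 | benzyl bromide | BrCc1ccccc1 | starting material
5 | 2-benzyloxy-3,4,5-trimethoxybenzaldehyde | COc1cc(C=O)c(OCc2ccccc2)c(OC)c1OC | intermediate
6 | 2-benzyloxy-3,4,5-trimethoxyphenyl formate (not isolated) | COc1cc(OC=O)c(OCc2ccccc2)c(OC)c1OC | intermediate
7 | 2-benzyloxy-3,4,5-trimethoxyphenol | COc1cc(O)c(OCc2ccccc2)c(OC)c1OC | intermediate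
8 | 3,4,5-trimethoxyphenylacetic acid | COc1cc(CC(=O)O)cc(OC)c1OC | starting material
9 | methyl 3,4,5-trimethoxyphenylacetate | COC(=O)Cc1cc(OC)c(OC)c(OC)c1 | intermediate
10 | methyl 2-bromo-2-(3,4,5-trimethoxyphenyl)acetate (racemic) | COC(=O)C(Br)c1cc(OC)c(OC)c(OC)c1 | intermediate
11 | methyl 2-(2-benzyloxy-3,4,5-trimethoxyphenoxy)-2-(3,4,5-trimethoxyphenyl)acetate (racemic) | COC(=O)C(Oc1cc(OC)c(OC)c(OC)c1OCc1ccccc1)c1cc(OC)c(OC)c(OC)c1 | intermediate
12 | 2-(2-benzyloxy-3,4,5-trimethoxyphenoxy)-2-(3,4,5-trimethoxyphenyl)acetic acid (racemic) | OC(=O)C(Oc1cc(OC)c(OC)c(OC)c1OCc1ccccc1)c1cc(OC)c(OC)c(OC)c1 | intermediate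
13 | 2-(2-benzyloxy-3,4,5-trimethoxyphenoxy)-2-(3,4,5-trimethoxyphenyl)acetic trifluoroacetic anhydride (racemic, not isolated) | O=C(OC(=O)C(F)(F)F)C(Oc1cc(OC)c(OC)c(OC)c1OCc1ccccc1)c1cc(OC)c(OC)c(OC)c1 | intermediate
14 | 7-benzyloxy-4,5,6-trimethoxy-2-(3,4,5-trimethoxyphenyl)benzofuran-3(2H)-one (racemic) | COc1cc(C2Oc3c(OCc4ccccc4)c(OC)c(OC)c(OC)c3C2=O)cc(OC)c1OC | intermediate
15 | 7-benzyloxy-3-(tert-butyldimethylsilyloxy)-4,5,6-trimethoxy-2-(3,4,5-trimethoxyphenyl)benzofuran | COc1cc(-c2oc3c(OCc4ccccc4)c(OC)c(OC)c(OC)c3c2O[Si](C)(C)C(C)(C)C)cc(OC)c1OC | intermediate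
16 | chloroform | ClC(Cl)Cl | starting material
17 | 3-benzyloxy-6b-(tert-butyldimethylsilyloxy)-1,1-dichloro-4,5,6-trimethoxy-1a-(3,4,5-trimethoxyphenyl)-1a,6b-dihydro-1H-cyclopropa[b]benzofuran (racemic, cis-fused, not isolated) | COc1cc(C23Oc4c(OCc5ccccc5)c(OC)c(OC)c(OC)c4C2(O[Si](C)(C)C(C)(C)C)C3(Cl)Cl)cc(OC)c1OC | intermediate
18 | 8-benzyloxy-4-(tert-butyldimethylsilyloxy)-3-chloro-5,6,7-trimethoxy-2-(3,4,5-trimethoxyphenyl)chromenylium chloride (not isolated) | COc1cc(-c2[o+]c3c(OCc4ccccc4)c(OC)c(OC)c(OC)c3c(O[Si](C)(C)C(C)(C)C)c2Cl)cc(OC)c1OC.[Cl-] | intermediate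
19 | 8-benzyloxy-3-chloro-5,6,7,3',4',5'-hexamethoxyflavone | COc1cc(-c2oc3c(OCc4ccccc4)c(OC)c(OC)c(OC)c3c(=O)c2Cl)cc(OC)c1OC | intermediate
20 | 8-hydroxy-5,6,7,3',4',5'-hexamethoxyflavone | COc1cc(-c2cc(=O)c3c(OC)c(OC)c(OC)c(O)c3o2)cc(OC)c1OC | target

**Step count and risks**

Total steps: 11. Longest linear sequence: 9 steps (steps 1, 2, 3, 6, 7, 8, 9, 10, 11).

Steps most likely to fail:

1. Step 10. tert-Butoxide may strip the silyl group before the carbene arrives, so that the free enolate is dichloromethylated at C2 (Reimer–Tiemann-type) instead of cyclopropanated. The carbene may also be consumed by alkoxide faster than by the hindered tetrasubstituted enol ether, or the pyranone formed may be opened by alkoxide addition at C2. The fallback uses known chemistry and builds ring C by cyclisation instead of expansion. It sets out from 7: ortho-acetylation with Ac2O and BF3·OEt2 (Fries-type) should give 1-(3-benzyloxy-2-hydroxy-4,5,6-trimethoxyphenyl)ethan-1-one F1. Claisen–Schmidt condensation with commercial 3,4,5-trimethoxybenzaldehyde (KOH, EtOH) should give (E)-1-(3-benzyloxy-2-hydroxy-4,5,6-trimethoxyphenyl)-3-(3,4,5-trimethoxyphenyl)prop-2-en-1-one F2. Oxidative cyclisation with catalytic I2 in DMSO at 120 °C should give 8-benzyloxy-5,6,7,3',4',5'-hexamethoxyflavone F3. Hydrogenolysis (H2, 10% Pd/C, EtOAc) then comes back to the route at 20.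

2. Step 8. The α-aryloxy acyl cation may lose carbon monoxide, the acid medium may remove the benzyl ether or trifluoroacetylate ring A, and the enolisable C2–H of the product may autoxidise during isolation. The fallback forms the ketone–arene bond first with an electrophile that has no α-oxygen and closes the ring through oxygen. It sets out from 7 and 8: C-acylation mediated by BF3·OEt2 at 80 °C should give 1-(3-benzyloxy-2-hydroxy-4,5,6-trimethoxyphenyl)-2-(3,4,5-trimethoxyphenyl)ethan-1-one F4. α-Bromination with CuBr2 in refluxing EtOAc–CHCl3 should give 1-(3-benzyloxy-2-hydroxy-4,5,6-trimethoxyphenyl)-2-bromo-2-(3,4,5-trimethoxyphenyl)ethan-1-one F5. K2CO3 in acetone then closes the O1–C2 bond by intramolecular SN2 and comes back to the route at 14.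

3. Step 11. Hydrogenation may run on to reduce the C2=C3 bond of ring C to the flavanone, or the C–Cl hydrogenolysis may stall as chloride accumulates on the catalyst. The fallback separates the two cleavages and avoids hydrogen gas. It sets out from 19: acidolytic debenzylation with TFA and pentamethylbenzene as cation scavenger should give 3-chloro-8-hydroxy-5,6,7,3',4',5'-hexamethoxyflavone F6. Homogeneous palladium-catalysed formate reduction of the C–Cl bond (Pd(OAc)2, SPhos, HCO2Na, DMF, 80 °C) then comes back to the route at 20.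

**Further compounds**

F1 | step 10 | 1-(3-benzyloxy-2-hydroxy-4,5,6-trimethoxyphenyl)ethan-1-one | CC(=O)c1c(O)c(OCc2ccccc2)c(OC)c(OC)c1OC
F2 | step 10 | (E)-1-(3-benzyloxy-2-hydroxy-4,5,6-trimethoxyphenyl)-3-(3,4,5-trimethoxyphenyl)prop-2-en-1-one | COc1cc(/C=C/C(=O)c2c(O)c(OCc3ccccc3)c(OC)c(OC)c2OC)cc(OC)c1OC
F3 | step 10 | 8-benzyloxy-5,6,7,3',4',5'-hexamethoxyflavone | COc1cc(-c2cc(=O)c3c(OC)c(OC)c(OC)c(OCc4ccccc4)c3o2)cc(OC)c1OC
F4 | step 8 | 1-(3-benzyloxy-2-hydroxy-4,5,6-trimethoxyphenyl)-2-(3,4,5-trimethoxyphenyl)ethan-1-one | COc1cc(CC(=O)c2c(O)c(OCc3ccccc3)c(OC)c(OC)c2OC)cc(OC)c1OC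
F5 | step 8 | 1-(3-benzyloxy-2-hydroxy-4,5,6-trimethoxyphenyl)-2-bromo-2-(3,4,5-trimethoxyphenyl)ethan-1-one (racemic) | COc1cc(C(Br)C(=O)c2c(O)c(OCc3ccccc3)c(OC)c(OC)c2OC)cc(OC)c1OC
F6 | step 11 | 3-chloro-8-hydroxy-5,6,7,3',4',5'-hexamethoxyflavone | COc1cc(-c2oc3c(O)c(OC)c(OC)c(OC)c3c(=O)c2Cl)cc(OC)c1OC
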